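**Retrosynthetic overview**

- The target is 2-hydroxy-5-methoxy-3-nonadecyl-1,4-benzoquinone, with ring A numbered C1(=O), C2(OH), C3(C19H39), C4(=O), C5(OCH3), C6(H). It is traced back through its O-silyl quinone to a para-methoxyphenol that carries all four ring oxygens.
- The strategy rests on this feature: the para oxygens on C1 and C4 are the CO-derived carbon and the carbene carbon of a Dötz phenol, C2(O)–C3(chain) is a siloxyalkyne, and C5(OCH3)=C6(H) is a 1-methoxyvinyl group.
- Key disconnection: C3–C4, C1–C2 and C1–C6 are cut at once, giving Cr(CO)5[=C(OCH3)C(OCH3)=CH2], C19H39C≡COSi(iPr)3 and one CO ligand.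
- The carbene comes from methyl vinyl ether, Cr(CO)6 and CH3OSO2CF3; the siloxyalkyne comes from ethyl eicosanoate and CH2Br2 by ynolate homologation and O-silylation.
- Ring order: ring A is the only ring and is closed in step 3; oxidation to the quinone and desilylation follow.

Key step: step 3

Remark: the target is achiral and is taken as the 2-hydroxy-1,4-quinone tautomer drawn, so no stereocontrol is needed.

**Route**

Step 1
Reactants: 1 methyl vinyl ether; 2 chromium hexacarbonyl, Cr(CO)6
Product: 5 pentacarbonyl[methoxy(1-methoxyvinyl)carbene]chromium, via 1-methoxyvinyllithium 3 (not isolated), via lithium acylchromate 4 (not isolated)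
Conditions: t-BuLi, THF, −78 → 0 °C; Cr(CO)6, Et2O, 0 → 25 °C; evaporate; CH3OSO2CF3, CH2Cl2, 0 °C
Reagents that add atoms: methyl trifluoromethanesulfonate, COS(=O)(=O)C(F)(F)F
Why: Fischer carbene synthesis, in which α-lithiation of the enol ether gives 3, addition to a CO ligand of Cr(CO)6 gives acylchromate 4, and the hard methylating agent alkylates 4 on oxygen, as is established for lithiated cyclic enol ethers.

Step 2
Reactants: 6 ethyl eicosanoate; 7 dibromomethane
Product: 10 triisopropyl(henicos-1-yn-1-yloxy)silane, via lithium dibromoenolate 8 (not isolated), via lithium ynolate 9 (not isolated)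
Conditions: lithium 2,2,6,6-tetramethylpiperidide (LiTMP), THF, −78 °C (7, then 6); LiN(SiMe3)2, −78 °C; n-BuLi, −78 → 25 °C; iPr3SiCl, −78 → 25 °C
Reagents that add atoms: chlorotriisopropylsilane, CC(C)[Si](Cl)(C(C)C)C(C)C
Why: Kowalski ester homologation, in which LiCHBr2 adds to the ester, the dibromo enolate 8 undergoes Br–Li exchange and a carbenoid 1,2-shift to ynolate 9, and a bulky silyl chloride traps the ynolate on oxygen to give an isolable triisopropylsilyl ynol ether.

Step 3
Reactants: 5 pentacarbonyl[methoxy(1-methoxyvinyl)carbene]chromium; 10 triisopropyl(henicos-1-yn-1-yloxy)silane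
Product: 12 4,5-dimethoxy-3-nonadecyl-2-(triisopropylsilyloxy)phenol, via tricarbonylchromium arene complex 11 (not isolated)
Conditions: 10 (1.5 equiv), degassed THF, 50 °C, Ar; then air, 25 °C, filtration through Celite
Reagents that add atoms: none
Why: Proposed new method: thermal loss of one CO from the zerovalent chromium carbene 5 opens a site for alkyne 10, whose nucleophilic chain-bearing carbon bonds to the electrophilic carbene carbon (C3–C4) so that the silyloxy carbon becomes the new chromium-bound carbene centre, and CO insertion there (C1–C2) gives a chromium-complexed dienylketene. Ring A then closes by 6π electrocyclisation of the ketene carbon onto the vinyl CH2 (C1–C6), and tautomerisation of the cyclohexadienone gives arene complex 11, from which air releases phenol 12. The closest known reaction is the Dötz benzannulation of alkenyl(alkoxy)carbene chromium complexes, cyclic 1-alkoxyvinyl ones included, with ordinary alkynes, together with the insertion of ynamines into such carbenes with the same polarity; a siloxyalkyne has not been shown as the alkyne partner. No stereocentre is formed. The step needs the regiochemistry chain-beside-C4 and silyloxy-beside-C1, which the ynol ether polarisation and the bulk of the iPr3SiO group (the large substituent takes the position next to the CO-derived carbon) both favour, and it needs CO insertion to outrun cyclobutenone and five-membered-ring paths, for which the alkoxycarbene, the ether solvent and the moderate temperature are chosen.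

Step 4
Reactants: 12 4,5-dimethoxy-3-nonadecyl-2-(triisopropylsilyloxy)phenol
Product: 13 5-methoxy-3-nonadecyl-2-(triisopropylsilyloxy)-1,4-benzoquinone
Conditions: (NH4)2Ce(NO3)6 (2.2 equiv), CH3CN–THF–H2O, 0 °C
Reagents that add atoms: water, O
Why: Oxidative demethylation of a para-methoxyphenol by tetravalent cerium, in which two one-electron oxidations give an aryloxy cation, water adds at C4 and methanol is lost, so that only the C1/C4 pair can become the para-quinone while the C5 methoxy and the silyl ether remain spectators.

Step 5
Reactants: 13 5-methoxy-3-nonadecyl-2-(triisopropylsilyloxy)-1,4-benzoquinone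
Product: 14 Irisoquin-C (2-hydroxy-5-methoxy-3-nonadecyl-1,4-benzoquinone)
Conditions: Bu4NF, AcOH, THF, 0 °C
Reagents that add atoms: none
Why: Silyl ether cleavage by fluoride, which is easy here because the Si–O bond is that of a silyl ester of a vinylogous acid, with acetic acid buffering to protect the base-sensitive methoxyquinone.

**Compound list**

1 | methyl vinyl ether | COC=C | starting material
2 | chromium hexacarbonyl, Cr(CO)6 | O=C=[Cr](=C=O)(=C=O)(=C=O)(=C=O)=C=O | starting material
3 | 1-methoxyvinyllithium | [Li]C(=C)OC | intermediate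
4 | lithium pentacarbonyl(2-methoxyacryloyl)chromate, Li[Cr(CO)5(C(O)C(OCH3)=CH2)] | [Li+].[O-]C(C(=C)OC)=[Cr](=C=O)(=C=O)(=C=O)(=C=O)=C=O | intermediate
5 | pentacarbonyl[methoxy(1-methoxyvinyl)carbene]chromium, Cr(CO)5[=C(OCH3)C(OCH3)=CH2] | COC(C(=C)OC)=[Cr](=C=O)(=C=O)(=C=O)(=C=O)=C=O | intermediate
6 | ethyl eicosanoate | CCCCCCCCCCCCCCCCCCCC(=O)OCC | starting material
7 | dibromomethane | BrCBr | starting material
8 | lithium 1,1-dibromohenicos-1-en-2-olate | CCCCCCCCCCCCCCCCCCCC([O-])=C(Br)Br.[Li+] | intermediate
9 | lithium henicos-1-yn-1-olate | CCCCCCCCCCCCCCCCCCCC#C[O-].[Li+] | intermediate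
10 | triisopropyl(henicos-1-yn-1-yloxy)silane | CCCCCCCCCCCCCCCCCCCC#CO[Si](C(C)C)(C(C)C)C(C)C | intermediate
11 | tricarbonyl[η6-4,5-dimethoxy-3-nonadecyl-2-(triisopropylsilyloxy)phenol]chromium (arene and Cr(CO)3 written as two parts) | CCCCCCCCCCCCCCCCCCCc1c(OC)c(OC)cc(O)c1O[Si](C(C)C)(C(C)C)C(C)C.[Cr](=C=O)(=C=O)=C=O | intermediate
12 | 4,5-dimethoxy-3-nonadecyl-2-(triisopropylsilyloxy)phenol | CCCCCCCCCCCCCCCCCCCc1c(OC)c(OC)cc(O)c1O[Si](C(C)C)(C(C)C)C(C)C | intermediate
13 | 5-methoxy-3-nonadecyl-2-(triisopropylsilyloxy)-1,4-benzoquinone | CCCCCCCCCCCCCCCCCCCC1=C(O[Si](C(C)C)(C(C)C)C(C)C)C(=O)C=C(OC)C1=O | intermediate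
14 | Irisoquin-C, 2-hydroxy-5-methoxy-3-nonadecyl-1,4-benzoquinone | CCCCCCCCCCCCCCCCCCCC1=C(O)C(=O)C=C(OC)C1=O | target

**Step count**

Total: 5 steps. Longest linear sequence: 4 steps (step 1 or step 2, then steps 3, 4 and 5).

**Steps most likely to fail**

1. Step 3. The siloxyalkyne may insert without CO uptake and stall as a heteroatom-stabilised dienyl(siloxy)carbene, or it may leave the ketene stage by a [2+2] or five-membered-ring path, so that ring A does not close. Migration of the silyl group to the neighbouring phenol oxygen would be harmless, since both isomers lead to the same quinone. The fallback uses known chemistry and replaces the benzannulation by radical alkylation of a preformed quinone. It sets out from ethyl eicosanoate 6. Saponification (NaOH, EtOH–H2O, reflux; then HCl) gives eicosanoic acid F1. DCC and H2O2 in CH2Cl2 at 0 °C give dieicosanoyl peroxide F2. Heating F2 with commercial 2,5-dihydroxy-1,4-benzoquinone F3 in AcOH at 95 °C should release the nonadecyl radical by decarboxylation and add it to the quinone (Fieser-type peroxide alkylation), giving 2,5-dihydroxy-3-nonadecyl-1,4-benzoquinone F4. Methanol with catalytic H2SO4 at reflux should then etherify the unhindered C5 hydroxyl as a vinylogous ester and leave the hydroxyl beside the chain free. The fallback comes back to the route at the target 14.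

2. Step 4. One-electron oxidation of the very electron-rich ring by tetravalent cerium may take the ortho-quinone path with loss of the silyl group, or may over-oxidise the ring. The fallback sets out from phenol 12 and uses a two-electron oxidative dearomatisation. PhI(OAc)2 in MeOH at 0 °C should give the para-quinone monoketal 4,4,5-trimethoxy-3-nonadecyl-2-(triisopropylsilyloxy)cyclohexa-2,5-dien-1-one F5. Mild hydrolysis of the ketal (aqueous oxalic acid, THF, 25 °C) then comes back to the route at quinone 13.

3. Step 2. The waxy C20 ester may come out of solution at −78 °C, so that addition of LiCHBr2 and the carbenoid rearrangement stay incomplete, and silylation may fall on carbon to give a silylketene. The fallback sets out from ethyl eicosanoate 6 and makes the ynolate by oxidation of an acetylide instead of by homologation. i-Bu2AlH in CH2Cl2 at −78 °C gives eicosanal F6. The Ohira–Bestmann reagent (dimethyl 1-diazo-2-oxopropylphosphonate, K2CO3, MeOH, 25 °C) gives henicos-1-yne F7. Deprotonation with n-BuLi, oxygen transfer from LiOOt-Bu (from t-BuOOH and LiN(SiMe3)2, THF, −78 → 0 °C) and trapping with iPr3SiOSO2CF3 pass through ynolate 9 and come back to the route at siloxyalkyne 10.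

**Further compounds**

F1 | step 3 | eicosanoic acid | CCCCCCCCCCCCCCCCCCCC(=O)O
F2 | step 3 | dieicosanoyl peroxide | CCCCCCCCCCCCCCCCCCCC(=O)OOC(=O)CCCCCCCCCCCCCCCCCCC
F3 | step 3 | 2,5-dihydroxy-1,4-benzoquinone | O=C1C=C(O)C(=O)C=C1O
F4 | step 3 | 2,5-dihydroxy-3-nonadecyl-1,4-benzoquinone | CCCCCCCCCCCCCCCCCCCC1=C(O)C(=O)C=C(O)C1=O
F5 | step 4 | 4,4,5-trimethoxy-3-nonadecyl-2-(triisopropylsilyloxy)cyclohexa-2,5-dien-1-one | CCCCCCCCCCCCCCCCCCCC1=C(O[Si](C(C)C)(C(C)C)C(C)C)C(=O)C=C(OC)C1(OC)OC
F6 | step 2 | eicosanal | CCCCCCCCCCCCCCCCCCCC=O
F7 | step 2 | henicos-1-yne | CCCCCCCCCCCCCCCCCCCC#C
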